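## The problem

Compound 22 is a 2-aryl-4H-chromen-4-one: benzo ring A is fused to pyranone ring C along C4a–C8a, and ring B is joined to C2 by a C–C bond that carries an ortho methoxy group. It has no stereocentre, so every difficulty is one of regiochemistry and chemoselectivity. Ring A bears oxygen on C5, C7, C8 and, as O1, on C8a: a vicinal triad plus one isolated oxygen, with O1 at an end of the triad. Substitution on a symmetric tetraoxygenated benzene cannot distinguish the two free positions, so this pattern has to be fixed by construction. The six oxygens must end in two classes, four methyl ethers (C3, C7, C8, C2') and two free phenols (C5, C4'). The phenol protecting groups therefore have to leave under conditions that spare methyl ethers; the 3-methoxy group (next to the carbonyl) and the 8-methoxy group (flanked by O1 and the 7-methoxy group) are the most exposed to Lewis acids. The pyranone opens at C2 with hot hydroxide or alkoxide, 5-hydroxy-7,8-dioxygenated flavones can isomerise to the 5,6,7 series in hot strong acid (Wessely–Moser), and 2,4-dialkoxybenzyl derivatives of ring B ionise easily in acid, so the end game must be mild. The enabling feature is C3: one carbon without hydrogen, carrying one heteroatom, between C2 (O1 and aryl) and C4 (carbonyl). Excising it leaves a 2-arylbenzofuran-3-ol whose C2=C3 bond is an enol ether oxygenated on both carbons, so C3 can be returned as a halocarbene with enlargement of the furan to ring C.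

## Retrosynthesis

**22 from 21.** The two O–isopropyl bonds at O5 and O4' are cut. Benzyl at O4' is excluded because it would offer a second benzylic CH2 to the amide base used earlier. A methyl ether at O5 would force a chelation-controlled demethylation next to the 3-methoxy and 8-methoxy groups. With isopropyl on both oxygens, one Lewis-acid dealkylation of secondary ethers frees both phenols, at no cost in steps. Precursor 21 has no free phenol and is stable to base. The forward step must cleave two secondary alkyl ethers and leave four methyl ethers.

**21 from 20.** The C3–OMe bond is cut to a C3–Br bond. Delivering C3 already methoxylated is not realistic, because alkoxyhalocarbenes are nucleophilic and do not add to electron-rich alkenes, whereas a dihalocarbene does and leaves a halogen as a handle. The forward step is a palladium-catalysed C–O coupling; reductive elimination must outrun β-hydride elimination, and methoxide must be kept low enough to spare C2.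

**20 from 16 and bromoform 17 (key disconnection).** C2–C3 and C3–C4 are cut and ring C contracts to the furan of silyl ether 16. The neighbouring cuts, O1–C2 by cyclodehydration of a 1,3-diketone or oxidative closure of a chalcone, need an ω-methoxyacetophenone or fail for 6'-alkoxy chalcones, which tend to give aurones. Here the precursor is a benzofuran that one anionic ring closure provides, and the one-carbon unit is the cheapest possible. The forward step needs carbene addition to the enol ether alone and opening of the adduct at the ring-fusion bond.

**16 from 14.** The furan C2–C3 bond (benzylic carbon to ester carbonyl) and the O–Si bond are cut. The alternative, arylation of a preformed benzofuran-3-one at C2, needs that ketone to be made separately. The chosen cut turns the ring into a benzyl aryl ether of a salicylate, 14, and closes it by a Dieckmann-type 5-exo-trig acylation of the lithiated benzylic carbon. The base must deprotonate only this CH2, which is why O4' carries isopropyl; the enolate is trapped on oxygen in the same flask.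

**14 from 10 and 13.** The benzylic C–O bond is cut. A Mitsunobu etherification is preferred to a Williamson reaction because 2,4-dialkoxybenzyl halides self-condense. Alcohol 13 comes from aldehyde 12 by reduction, and 12 from commercial 4-hydroxy-2-methoxybenzaldehyde 11 by O-isopropylation.

**10 from 6 via 9 and 8.** The bond from the ring to the ester carbon is cut. Phenol 6 has a single free ortho position, so a magnesium-mediated ortho-formylation places the carbon exactly where C4 of the flavone must be, giving aldehyde 8. Oxidation to acid 9 and esterification to 10 then only adjust the oxidation state. Carboxylation of the phenol directly would be shorter but is less reliable on this substitution pattern.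

**6 from 1 via 5, 4 and 2.** The oxygen pattern is traced to commercial 3-hydroxy-4,5-dimethoxybenzaldehyde 1. Its phenol becomes O1 and is masked as the benzyl ether 2; its formyl group is exchanged for oxygen (Baeyer–Villiger/Dakin) to give phenol 4, which becomes the isolated O5 and is isopropylated to 5. Hydrogenolysis then frees phenol 6. The triad and the isolated oxygen are thus distinguished from the start, with no regiochemical choice anywhere.

## Roads not taken

**Alternative 1:** The cut takes C4 out of the skeleton: C4a–C4 and C3–C4 are broken and C4 becomes a one-carbon gas. In the forward step Pd(dba)2 (zerovalent palladium) with a bisphosphine would assemble the 2-methoxy-1,3-diketone A1 from the ring A aryl iodide A2, the enolate of the ring B methoxymethyl ketone A3 and carbon monoxide A4.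
- Merits: the route is convergent, the 3-methoxy group arrives with A3 so no late C–O coupling is needed, and A1 is the classical diketone precursor of a flavone reached without an acyl migration.
- Weak points: the iodine of A2 lies between two ortho oxygens on an electron-rich ring, so CO insertion and acyl transfer from a di-ortho-substituted arylpalladium will be slow. Direct, non-carbonylative α-arylation of A3 competes, and A1 is more acidic than A3 and can bind the catalyst.
- Further cost: the key step closes no ring. A2 needs the same differentiated ring A oxygen pattern as ester 10. Acetal removal with cyclodehydration, a chelation-controlled 5-demethylation and a debenzylation still follow.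
- Comparison: on convergence and on the C3 oxygen this road is better, and its length is about the same. The chosen plan sets against it a key step that builds C3 and closes ring C at once from 16, no pressurised toxic gas, no hindered carbonylative coupling, and release of the 5-hydroxyl without a selective demethylation.

**Alternative 2:** Here ring A is the ring that is made, by cutting C4a–C5. Heating would convert a hydroxycyclobutenone into the 5,8-dihydroxyflavone A5 through electrocyclic opening to a vinylketene, closure of the ketene carbon onto C5 of the pyranone and tautomerisation. The cyclobutenone A6 (racemic) would come from addition of the C6-lithiated pyranone A8 to the semisquarate A7.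
- Merits: the 5,8-oxygen pattern is set by construction, the 5-hydroxyl emerges free and chelated, and the unchelated 8-hydroxyl should be methylated selectively. In this respect the road is superior to the chosen one, which needs protecting groups for O5.
- Weak points: A8 is as much work as a flavone precursor. Its deprotonation at C6 competes with conjugate addition of the base, and the anion must pick the right carbonyl of A7. The vinylketene must close on an electron-poor pyranone carbon, and hydroquinone A5 is prone to air oxidation to the 5,8-quinone.
- Comparison: more steps of uncertain outcome precede the key step than in the chosen plan, where everything up to 16 is ether, ester and enolate chemistry on robust arenes. The chosen plan sets this reliability and a shorter sequence against the protecting-group-free ring A.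

**Alternative 3:** The cut is O1–C8a. Anodic oxidation in hexafluoroisopropanol would close ring C of the pivalate-protected flavone A9 by joining the enol oxygen of the 2-methoxy-1,3-diketone A10 to an unfunctionalised ring A carbon.
- Merits: ring A enters as a plain 2,4,5-trimethoxyphenyl ketone unit with no oxygen at C8a, so the seven steps leading to ester 10 would disappear. On paper this is the shortest route, and it uses no stoichiometric oxidant.
- Weak points: the closure must occur at a C–H that is ortho to the acyl group, ortho to only one methoxy group and meta to two, which is not the position of highest spin density in the arene radical cation. Both arenes and the enol of A10 are oxidised at similar potentials, and A9 is at least as oxidisable as A10, so over-oxidation threatens.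
- Further cost: a dehydrogenative C–O closure of this kind on such a substrate has no close analogy, and pivalate removal and a selective 5-demethylation still follow.
- Comparison: if it worked it would beat the chosen route by several steps. The chosen plan sets against that brevity that the site of ring closure is fixed by the covalent structure of 16, not by electronic preference, and that each of its bond-forming steps has a close analogy.

Key step: step 12

Remark on the chemistry: O5 is carried as an isopropyl ether like O4', so one mild BCl3 treatment frees both phenols; the adduct 18 is racemic and transient, and the target has no stereocentre.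

## Route

Step 1
Reactants: 1 3-hydroxy-4,5-dimethoxybenzaldehyde
Product: 2 3-(benzyloxy)-4,5-dimethoxybenzaldehyde
Conditions: BnBr, K2CO3, DMF, rt
Reagents that add atoms: benzyl bromide, SMILES BrCc1ccccc1
Why: Williamson etherification of the only phenol; the benzyl group masks the oxygen that later becomes O1 and is removable by hydrogenolysis beside methyl and isopropyl ethers.

Step 2
Reactants: 2 3-(benzyloxy)-4,5-dimethoxybenzaldehyde
Product: 4 3-(benzyloxy)-4,5-dimethoxyphenol, via aryl formate 3 (not isolated)
Conditions: mCPBA, CH2Cl2, 0 °C to rt; then K2CO3 (cat.), MeOH, rt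
Reagents that add atoms: 3-chloroperoxybenzoic acid, SMILES OOC(=O)c1cccc(Cl)c1
Why: Baeyer–Villiger (Dakin-type) oxidation; the electron-rich trialkoxyaryl group migrates in preference to hydrogen, and the formate 3 is methanolysed to the phenol, which becomes O5.

Step 3
Reactants: 4 3-(benzyloxy)-4,5-dimethoxyphenol
Product: 5 1-(benzyloxy)-2,3-dimethoxy-5-(propan-2-yloxy)benzene
Conditions: 2-bromopropane, K2CO3, DMF, 60 °C
Reagents that add atoms: 2-bromopropane, SMILES CC(C)Br
Why: Williamson etherification of an unhindered phenoxide with a secondary bromide; an excess of the bromide covers loss by elimination.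

Step 4
Reactants: 5 1-(benzyloxy)-2,3-dimethoxy-5-(propan-2-yloxy)benzene
Product: 6 2,3-dimethoxy-5-(propan-2-yloxy)phenol
Conditions: H2 (1 atm), Pd/C, EtOAc, rt
Reagents that add atoms: none
Why: Hydrogenolysis of the benzyl ether; methyl and isopropyl aryl ethers are inert to these conditions.

Step 5
Reactants: 6 2,3-dimethoxy-5-(propan-2-yloxy)phenol
Product: 8 2-hydroxy-3,4-dimethoxy-6-(propan-2-yloxy)benzaldehyde, via hydroxymethylphenol 7 (not isolated)
Conditions: MgCl2, Et3N, (CH2O)n, MeCN, reflux
Reagents that add atoms: paraformaldehyde (reacts as formaldehyde), SMILES C=O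
Why: Magnesium-mediated ortho-formylation of phenols (Casnati–Skattebøl); the magnesium phenoxide delivers formaldehyde only to the ortho position, of which one is free, and the benzylic alkoxide 7 is oxidised in the flask by hydride transfer to a second formaldehyde.

Step 6
Reactants: 8 2-hydroxy-3,4-dimethoxy-6-(propan-2-yloxy)benzaldehyde
Product: 9 2-hydroxy-3,4-dimethoxy-6-(propan-2-yloxy)benzoic acid
Conditions: NaClO2, NaH2PO4, 2-methyl-2-butene, t-BuOH/H2O, 0 °C to rt
Reagents that add atoms: sodium chlorite, SMILES [Na+].[O-]Cl=O
Why: Pinnick (Lindgren) oxidation, which tolerates phenolic aldehydes and, unlike peracids, cannot trigger a Dakin reaction; the alkene scavenges hypochlorite and a cold, weakly acidic work-up avoids decarboxylation of the 2,6-dioxygenated acid.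

Step 7
Reactants: 9 2-hydroxy-3,4-dimethoxy-6-(propan-2-yloxy)benzoic acid
Product: 10 methyl 2-hydroxy-3,4-dimethoxy-6-(propan-2-yloxy)benzoate
Conditions: MeI, KHCO3, DMF, rt
Reagents that add atoms: iodomethane, SMILES CI
Why: SN2 alkylation of the carboxylate; hydrogen carbonate is too weak to ionise the hydrogen-bonded salicylate phenol, and the absence of acid avoids protodecarboxylation.

Step 8
Reactants: 11 4-hydroxy-2-methoxybenzaldehyde
Product: 12 2-methoxy-4-(propan-2-yloxy)benzaldehyde
Conditions: 2-bromopropane, K2CO3, DMF, 60 °C
Reagents that add atoms: 2-bromopropane, SMILES CC(C)Br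
Why: Williamson etherification of an acidic para-formyl phenol; isopropyl is chosen because it has no acidic benzylic hydrogen and is cleaved by BCl3 beside methyl ethers.

Step 9
Reactants: 12 2-methoxy-4-(propan-2-yloxy)benzaldehyde
Product: 13 [2-methoxy-4-(propan-2-yloxy)phenyl]methanol
Conditions: NaBH4, MeOH, 0 °C
Reagents that add atoms: none
Why: Borohydride reduction of an aryl aldehyde; a neutral work-up is used because the electron-rich benzylic alcohol ionises in acid.

Step 10
Reactants: 10 methyl 2-hydroxy-3,4-dimethoxy-6-(propan-2-yloxy)benzoate; 13 [2-methoxy-4-(propan-2-yloxy)phenyl]methanol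
Product: 14 methyl 3,4-dimethoxy-2-{[2-methoxy-4-(propan-2-yloxy)phenyl]methoxy}-6-(propan-2-yloxy)benzoate
Conditions: PPh3, DIAD, THF, 0 °C to rt
Reagents that add atoms: none
Why: Mitsunobu etherification of a salicylate phenol with a primary benzylic alcohol; it avoids the 2,4-dialkoxybenzyl halide, which self-condenses, and runs under neutral conditions that the acid-labile benzylic ether tolerates.

Step 11
Reactants: 14 methyl 3,4-dimethoxy-2-{[2-methoxy-4-(propan-2-yloxy)phenyl]methoxy}-6-(propan-2-yloxy)benzoate
Product: 16 tert-butyl({6,7-dimethoxy-2-[2-methoxy-4-(propan-2-yloxy)phenyl]-4-(propan-2-yloxy)-1-benzofuran-3-yl}oxy)dimethylsilane, via lithium benzofuranolate 15 (not isolated)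
Conditions: LiN(iPr)2 (2.5 equiv), THF, −78 to 0 °C; then TBSCl, DMPU, −78 °C to rt
Reagents that add atoms: tert-butyl(chloro)dimethylsilane, SMILES CC(C)(C)[Si](C)(C)Cl
Why: Dieckmann-type closure: the aryloxy-substituted benzylic CH2, the only such position in 14, is lithiated with guidance from the ester carbonyl and the 2'-methoxy group and attacks the ester 5-exo-trig; loss of methoxide and a second deprotonation give the aromatic enolate 15, which silylates on oxygen because that retains the benzofuran.

Step 12
Reactants: 16 tert-butyl({6,7-dimethoxy-2-[2-methoxy-4-(propan-2-yloxy)phenyl]-4-(propan-2-yloxy)-1-benzofuran-3-yl}oxy)dimethylsilane; 17 bromoform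
Product: 20 3-bromo-7,8-dimethoxy-2-[2-methoxy-4-(propan-2-yloxy)phenyl]-5-(propan-2-yloxy)-4H-chromen-4-one, via dibromocyclopropane 18 (not isolated), via silyloxybenzopyrylium bromide 19 (not isolated)
Conditions: CHBr3, KOtBu, hexane/toluene, −30 °C to rt; aq. NaHCO3
Reagents that add atoms: none
Why: KOtBu deprotonates 17 and the tribromomethyl anion loses bromide to give dibromocarbene, which adds in a concerted [2+1] manner to the C2=C3 bond of 16, the only doubly oxygenated enol ether π bond, to give the cis-fused dibromocyclopropane 18. The bromide syn to the five-membered ring then ionises with disrotatory cyclopropyl-to-allyl opening in which the ring-fusion bond (the old C2–C3 bond) breaks, pushed by the lone pairs of O1 and of the silyloxy oxygen, and the cation formed is the aromatic 3-bromo-4-silyloxybenzopyrylium 19. Bromide, or the aqueous quench, takes the silyl group from the oxocarbenium oxygen and leaves the 4-pyranone 20. Ring C is therefore made by enlargement of the furan and not by a cyclisation: C2–C3 and C3–C4 form in the cycloaddition and the six-membered ring appears when the shared bond of the bicyclo[3.1.0] unit is cut. The closest known reactions are the Ciamician–Dennstedt enlargement of indoles and benzofurans with dihalocarbenes and the dihalocarbene ring expansion of cyclic silyl enol ethers to 2-halo enones, which this substrate combines. The two stereocentres of 18 are transient and cis by necessity, and none remains in 20. The step needs chemoselectivity for the enol ether over the alkoxyarenes and over attack of tert-butoxide on silicon: the first follows from the much higher nucleophilicity of the 2,3-dioxygenated double bond, and the second is the reason for the bulky silyl group, the non-polar solvent and the low temperature, since a free enolate would be dibromomethylated at C2 instead. Only cleavage of the fusion bond gives a cation stabilised by both oxygens, so the direction of opening is secured by the substrate.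

Step 13
Reactants: 20 3-bromo-7,8-dimethoxy-2-[2-methoxy-4-(propan-2-yloxy)phenyl]-5-(propan-2-yloxy)-4H-chromen-4-one
Product: 21 3,7,8-trimethoxy-2-[2-methoxy-4-(propan-2-yloxy)phenyl]-5-(propan-2-yloxy)-4H-chromen-4-one
Conditions: Pd(OAc)2 (cat.), tBuBrettPhos (cat.), Cs2CO3, MeOH, toluene, 80 °C
Reagents that add atoms: methanol, SMILES CO
Why: Palladium-catalysed C–O cross-coupling of a heteroaryl bromide with methanol; zerovalent palladium formed in the flask inserts into the C3–Br bond, the bulky biarylphosphine speeds C–O reductive elimination over β-hydride elimination, and carbonate keeps free methoxide too low to attack C2 of the pyranone.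

Step 14
Reactants: 21 3,7,8-trimethoxy-2-[2-methoxy-4-(propan-2-yloxy)phenyl]-5-(propan-2-yloxy)-4H-chromen-4-one
Product: 22 5-hydroxy-2-(4-hydroxy-2-methoxyphenyl)-3,7,8-trimethoxy-4H-chromen-4-one
Conditions: BCl3, CH2Cl2, −78 to 0 °C; then MeOH/H2O
Reagents that add atoms: none
Why: Lewis-acid dealkylation selective for secondary alkyl aryl ethers: the isopropyl groups leave as 2-chloropropane by an SN1-like path, the one on O5 helped by chelation to the C4 carbonyl, while the methyl ethers do not react at this temperature.

## Compound list

1 | 3-hydroxy-4,5-dimethoxybenzaldehyde | COc1cc(C=O)cc(O)c1OC | starting material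
2 | 3-(benzyloxy)-4,5-dimethoxybenzaldehyde | COc1cc(C=O)cc(OCc2ccccc2)c1OC | intermediate
3 | 3-(benzyloxy)-4,5-dimethoxyphenyl formate | COc1cc(OC=O)cc(OCc2ccccc2)c1OC | intermediate
4 | 3-(benzyloxy)-4,5-dimethoxyphenol | COc1cc(O)cc(OCc2ccccc2)c1OC | intermediate
5 | 1-(benzyloxy)-2,3-dimethoxy-5-(propan-2-yloxy)benzene | COc1cc(OC(C)C)cc(OCc2ccccc2)c1OC | intermediate
6 | 2,3-dimethoxy-5-(propan-2-yloxy)phenol | COc1cc(OC(C)C)cc(O)c1OC | intermediate
7 | 2-(hydroxymethyl)-5,6-dimethoxy-3-(propan-2-yloxy)phenol (present as its magnesium phenoxide) | COc1cc(OC(C)C)c(CO)c(O)c1OC | intermediate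
8 | 2-hydroxy-3,4-dimethoxy-6-(propan-2-yloxy)benzaldehyde | COc1cc(OC(C)C)c(C=O)c(O)c1OC | intermediate
9 | 2-hydroxy-3,4-dimethoxy-6-(propan-2-yloxy)benzoic acid | COc1cc(OC(C)C)c(C(=O)O)c(O)c1OC | intermediate
10 | methyl 2-hydroxy-3,4-dimethoxy-6-(propan-2-yloxy)benzoate | COC(=O)c1c(O)c(OC)c(OC)cc1OC(C)C | intermediate
11 | 4-hydroxy-2-methoxybenzaldehyde | COc1cc(O)ccc1C=O | starting material
12 | 2-methoxy-4-(propan-2-yloxy)benzaldehyde | COc1cc(OC(C)C)ccc1C=O | intermediate
13 | [2-methoxy-4-(propan-2-yloxy)phenyl]methanol | COc1cc(OC(C)C)ccc1CO | intermediate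
14 | methyl 3,4-dimethoxy-2-{[2-methoxy-4-(propan-2-yloxy)phenyl]methoxy}-6-(propan-2-yloxy)benzoate | COC(=O)c1c(OCc2ccc(OC(C)C)cc2OC)c(OC)c(OC)cc1OC(C)C | intermediate
15 | lithium 6,7-dimethoxy-2-[2-methoxy-4-(propan-2-yloxy)phenyl]-4-(propan-2-yloxy)-1-benzofuran-3-olate | [Li+].COc1cc(OC(C)C)ccc1-c1oc2c(OC)c(OC)cc(OC(C)C)c2c1[O-] | intermediate
16 | tert-butyl({6,7-dimethoxy-2-[2-methoxy-4-(propan-2-yloxy)phenyl]-4-(propan-2-yloxy)-1-benzofuran-3-yl}oxy)dimethylsilane | COc1cc(OC(C)C)ccc1-c1oc2c(OC)c(OC)cc(OC(C)C)c2c1O[Si](C)(C)C(C)(C)C | intermediate
17 | bromoform (tribromomethane) | BrC(Br)Br | starting material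
18 | tert-butyl({1,1-dibromo-3,4-dimethoxy-1a-[2-methoxy-4-(propan-2-yloxy)phenyl]-6-(propan-2-yloxy)-1,1a-dihydro-6bH-cyclopropa[b][1]benzofuran-6b-yl}oxy)dimethylsilane (racemic; cis ring fusion, the only one possible) | COc1cc(OC(C)C)ccc1C34Oc5c(OC)c(OC)cc(OC(C)C)c5C3(O[Si](C)(C)C(C)(C)C)C4(Br)Br | intermediate
19 | 3-bromo-4-{[tert-butyl(dimethyl)silyl]oxy}-7,8-dimethoxy-2-[2-methoxy-4-(propan-2-yloxy)phenyl]-5-(propan-2-yloxy)chromenylium bromide | [Br-].COc1cc(OC(C)C)ccc1-c1[o+]c2c(OC)c(OC)cc(OC(C)C)c2c(O[Si](C)(C)C(C)(C)C)c1Br | intermediate
20 | 3-bromo-7,8-dimethoxy-2-[2-methoxy-4-(propan-2-yloxy)phenyl]-5-(propan-2-yloxy)-4H-chromen-4-one | COc1cc(OC(C)C)ccc1-c1oc2c(OC)c(OC)cc(OC(C)C)c2c(=O)c1Br | intermediate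
21 | 3,7,8-trimethoxy-2-[2-methoxy-4-(propan-2-yloxy)phenyl]-5-(propan-2-yloxy)-4H-chromen-4-one | COc1cc(OC(C)C)ccc1-c1oc2c(OC)c(OC)cc(OC(C)C)c2c(=O)c1OC | intermediate
22 | 5-hydroxy-2-(4-hydroxy-2-methoxyphenyl)-3,7,8-trimethoxy-4H-chromen-4-one (5,4'-dihydroxy-3,7,8,2'-tetramethoxyflavone) | COc1cc(O)ccc1-c1oc2c(OC)c(OC)cc(O)c2c(=O)c1OC | target

## Step count and risks

Total: 14 steps. Longest linear sequence: 12 steps (steps 1–7 and 10–14, from 1); the ring B branch (steps 8 and 9) joins at step 10.

**Step 12 (key step).** The most likely failure is loss of the silyl group to tert-butoxide before the carbene arrives. The free enolate would then be alkylated at C2 and no ring enlargement would follow. Carbene addition could also be slow, because the double bond is tetrasubstituted and part of a furan. The fallback sets out from 16 and separates the carbon insertion from the halogenation. Cyclopropanation with Et2Zn and CH2I2 (Furukawa variant of the Simmons–Smith reaction) should give the siloxycyclopropane tert-butyl({3,4-dimethoxy-1a-[2-methoxy-4-(propan-2-yloxy)phenyl]-6-(propan-2-yloxy)-1,1a-dihydro-6bH-cyclopropa[b][1]benzofuran-6b-yl}oxy)dimethylsilane F1. Oxidative opening with FeCl3 in DMF followed by NaOAc (Ito–Saegusa ring expansion) cleaves the fusion bond and, after loss of HCl, should give the 3-unsubstituted flavone 7,8-dimethoxy-2-[2-methoxy-4-(propan-2-yloxy)phenyl]-5-(propan-2-yloxy)-4H-chromen-4-one F2. Lithiation of F2 at C3 with LiN(iPr)2 at −78 °C and quenching with 1,2-dibromotetrachloroethane returns to the route at 20.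

**Step 11.** Ring B is electron-rich, so the benzylic deprotonation may be slow or incomplete. The amide base could then attack the ester, or the anion could rearrange by a Wittig-type 1,2-shift; enolate 15 may also be oxidised at C2 by traces of air before it is silylated. The fallback sets out from 10 and forms the C2–aryl bond by cross-coupling instead.
- Alkylation of 10 with methyl bromoacetate and K2CO3 gives the diester methyl 3,4-dimethoxy-2-(2-methoxy-2-oxoethoxy)-6-(propan-2-yloxy)benzoate F3.
- Dieckmann condensation with KOtBu gives methyl 3-hydroxy-6,7-dimethoxy-4-(propan-2-yloxy)-1-benzofuran-2-carboxylate F4.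
- Saponification, acidification and gentle warming under argon give 6,7-dimethoxy-4-(propan-2-yloxy)-1-benzofuran-3(2H)-one F5.
- Commercial 4-bromo-3-methoxyphenol is isopropylated to 1-bromo-2-methoxy-4-(propan-2-yloxy)benzene F6.
- Palladium-catalysed α-arylation of F5 with F6 (Pd(OAc)2, P(tBu)3, LiN(SiMe3)2, toluene) forms enolate 15 in the flask, where the route is rejoined; silylation as in step 11 gives 16.

**Step 13.** β-Hydride elimination from the palladium methoxide would replace bromine by hydrogen. Methoxide could add to C2 and open the pyranone, and oxidative addition at the hindered, tetrasubstituted C3 may be slow. The fallback sets out from 20 and builds the C–O bond in two stages without an alkoxide bearing β-hydrogen. Miyaura borylation (B2pin2, KOAc, Pd(dppf)Cl2, dioxane) should give the boronate 7,8-dimethoxy-2-[2-methoxy-4-(propan-2-yloxy)phenyl]-5-(propan-2-yloxy)-3-(4,4,5,5-tetramethyl-1,3,2-dioxaborolan-2-yl)-4H-chromen-4-one F7. Oxidation with NaBO3·4H2O in THF/H2O gives the flavonol 3-hydroxy-7,8-dimethoxy-2-[2-methoxy-4-(propan-2-yloxy)phenyl]-5-(propan-2-yloxy)-4H-chromen-4-one F8. Methylation with MeI and K2CO3 in acetone rejoins the route at 21.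

**Step 6.** The hypochlorite by-product may chlorinate or oxidatively degrade the very electron-rich free phenol, and the 2,6-dioxygenated acid may decarboxylate on work-up. The fallback sets out from 8 and changes the order so that the oxidation is run on a capped phenol. Mitsunobu etherification of 8 with 13 gives the aldehyde 3,4-dimethoxy-2-{[2-methoxy-4-(propan-2-yloxy)phenyl]methoxy}-6-(propan-2-yloxy)benzaldehyde F9. Pinnick oxidation gives the acid 3,4-dimethoxy-2-{[2-methoxy-4-(propan-2-yloxy)phenyl]methoxy}-6-(propan-2-yloxy)benzoic acid F10. Esterification with MeI and K2CO3 rejoins the route at 14.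

## Further compounds

F1 | step 12 | tert-butyl({3,4-dimethoxy-1a-[2-methoxy-4-(propan-2-yloxy)phenyl]-6-(propan-2-yloxy)-1,1a-dihydro-6bH-cyclopropa[b][1]benzofuran-6b-yl}oxy)dimethylsilane (racemic, cis-fused) | COc1cc(OC(C)C)ccc1C23CC2(O[Si](C)(C)C(C)(C)C)c2c(OC(C)C)cc(OC)c(OC)c2O3
F2 | step 12 | 7,8-dimethoxy-2-[2-methoxy-4-(propan-2-yloxy)phenyl]-5-(propan-2-yloxy)-4H-chromen-4-one | COc1cc(OC(C)C)ccc1-c1cc(=O)c2c(OC(C)C)cc(OC)c(OC)c2o1
F3 | step 11 | methyl 3,4-dimethoxy-2-(2-methoxy-2-oxoethoxy)-6-(propan-2-yloxy)benzoate | COC(=O)COc1c(OC)c(OC)cc(OC(C)C)c1C(=O)OC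
F4 | step 11 | methyl 3-hydroxy-6,7-dimethoxy-4-(propan-2-yloxy)-1-benzofuran-2-carboxylate | COC(=O)c1oc2c(OC)c(OC)cc(OC(C)C)c2c1O
F5 | step 11 | 6,7-dimethoxy-4-(propan-2-yloxy)-1-benzofuran-3(2H)-one | COc1cc(OC(C)C)c2c(c1OC)OCC2=O
F6 | step 11 | 1-bromo-2-methoxy-4-(propan-2-yloxy)benzene | COc1cc(OC(C)C)ccc1Br
F7 | step 13 | 7,8-dimethoxy-2-[2-methoxy-4-(propan-2-yloxy)phenyl]-5-(propan-2-yloxy)-3-(4,4,5,5-tetramethyl-1,3,2-dioxaborolan-2-yl)-4H-chromen-4-one | COc1cc(OC(C)C)ccc1-c1oc2c(OC)c(OC)cc(OC(C)C)c2c(=O)c1B3OC(C)(C)C(C)(C)O3
F8 | step 13 | 3-hydroxy-7,8-dimethoxy-2-[2-methoxy-4-(propan-2-yloxy)phenyl]-5-(propan-2-yloxy)-4H-chromen-4-one | COc1cc(OC(C)C)ccc1-c1oc2c(OC)c(OC)cc(OC(C)C)c2c(=O)c1O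
F9 | step 6 | 3,4-dimethoxy-2-{[2-methoxy-4-(propan-2-yloxy)phenyl]methoxy}-6-(propan-2-yloxy)benzaldehyde | COc1cc(OC(C)C)ccc1COc1c(OC)c(OC)cc(OC(C)C)c1C=O
F10 | step 6 | 3,4-dimethoxy-2-{[2-methoxy-4-(propan-2-yloxy)phenyl]methoxy}-6-(propan-2-yloxy)benzoic acid | COc1cc(OC(C)C)ccc1COc1c(OC)c(OC)cc(OC(C)C)c1C(=O)O
A1 | alternative 1 | 1-[4-(benzyloxy)-2-methoxyphenyl]-2-methoxy-3-[3,4,6-trimethoxy-2-(methoxymethoxy)phenyl]propane-1,3-dione (enolisable centre, no fixed configuration) | COCOc1c(C(=O)C(OC)C(=O)c2ccc(OCc3ccccc3)cc2OC)c(OC)cc(OC)c1OC
A2 | alternative 1 | 2-iodo-1,4,5-trimethoxy-3-(methoxymethoxy)benzene | COCOc1c(I)c(OC)cc(OC)c1OC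
A3 | alternative 1 | 1-[4-(benzyloxy)-2-methoxyphenyl]-2-methoxyethan-1-one | COCC(=O)c1ccc(OCc2ccccc2)cc1OC
A4 | alternative 1 | carbon monoxide | [C-]#[O+]
A5 | alternative 2 | 2-[4-(benzyloxy)-2-methoxyphenyl]-5,8-dihydroxy-3,7-dimethoxy-4H-chromen-4-one | COc1cc(OCc2ccccc2)ccc1-c1oc2c(O)c(OC)cc(O)c2c(=O)c1OC
A6 | alternative 2 | 2-[4-(benzyloxy)-2-methoxyphenyl]-6-(1-hydroxy-2-methoxy-4-oxocyclobut-2-en-1-yl)-3-methoxy-4H-pyran-4-one (racemic) | COc1cc(OCc2ccccc2)ccc1-c1oc(C2(O)C(OC)=CC2=O)cc(=O)c1OC
A7 | alternative 2 | 3-methoxycyclobut-3-ene-1,2-dione | COC1=CC(=O)C1=O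
A8 | alternative 2 | 2-[4-(benzyloxy)-2-methoxyphenyl]-3-methoxy-4H-pyran-4-one | COc1cc(OCc2ccccc2)ccc1-c1occc(=O)c1OC
A9 | alternative 3 | 3-methoxy-4-(3,5,7,8-tetramethoxy-4-oxo-4H-chromen-2-yl)phenyl 2,2-dimethylpropanoate | CC(C)(C)C(=O)Oc1ccc(-c2oc3c(OC)c(OC)cc(OC)c3c(=O)c2OC)c(OC)c1
A10 | alternative 3 | 3-methoxy-4-[2-methoxy-3-oxo-3-(2,4,5-trimethoxyphenyl)propanoyl]phenyl 2,2-dimethylpropanoate (enolisable centre, no fixed configuration) | CC(C)(C)C(=O)Oc1ccc(C(=O)C(OC)C(=O)c2cc(OC)c(OC)cc2OC)c(OC)c1
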